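The charge is set aside here: each flask is judged by what can dissolve during its run.

    solid substrate ⇌ starting material, rate k1*(cs1 - [starting material]) while solid is left; crystals form when [starting material] > cs1 (cs1 = 0.066 M, k1 = 0.027 s⁻¹)
    target ⇌ isomer of the product (K2 = 2.0, k2 = 0.014 s⁻¹)
    starting material → target (k3 = 0.081 s⁻¹)
    starting material + target → side product (k4 = 0.71 L mol⁻¹ s⁻¹)

common to all: time 50 s

| charge | solid substrate |
|---|---|
| theta | 0.012 M |
| delta | 0.030 M |
| eta | 0.10 M |
| alpha | 0.30 M |

- percentages count the solid substrate that a species holds: one side product counts as two
- solid, in amounts per volume of the solution: solid substrate
- at the start none of the solid substrate is in solution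
- a step back or a flat step of under half a point counts as no turn
- "hardly changes" means that all values lie within two and a half points (for a concentration: within two and a half percent of the largest)
- run time (theta): 50 s

- share of target in all that became target or side product or isomer of the product for theta, delta, eta, alpha, in this order
- how that number moves from the first to the last of them (falls all the way / rises all the way / hardly changes / falls, then rises / rises, then falls)

**Dissolving capacity.** While solid substrate is left, [starting material] climbs towards a plateau (a quasi-steady state) where dissolving balances step 3. With step 4 set aside, that plateau is k1·cs1/(k1+k3) = 0.0165 M. It lies below the solubility, so no crystals form. The solid then feeds the solution at 0.00134 M s⁻¹, and at that pace 0.0668 M dissolve in 50 s, the dissolving capacity of the run.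

**Turned round.** For eta and alpha to part, the solid substrate in eta would have to vanish within the run. But eta's charge of 0.10 M exceeds the capacity by a factor of 1.50, and alpha's exceeds it further. Both solutions should therefore match, and the row should end flat. Delta's charge lies below the capacity, and theta's smaller charge lies under even the plateau. Step 4 needs starting material and target together, which speaks for a fall from theta to eta, but target made later has also had less time to pass into isomer of the product, which speaks against it. This reckoning weighs the two by no number, so it gives the flat end but no share. Should the share fall from theta to eta, the flat last step is no turn and the shape is a fall all the way.

**The forecast.** The forecast gives figures: 60 %, 55.3 %, 55 % and 55 %, with the shape falls all the way. Of eta and alpha it says: “so solid remains and the two runs are identical”.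

**The result.** The simulation gives 60.2 %, 56.8 %, 54.7 % and 54.7 %, with the shape falls all the way.

**What stands.** In 50 s, eta dissolves 0.0723 M and alpha 0.0723 M, each slightly above the capacity. At the reckoned feed, delta's charge clears in 22.4 s, and delta holds 0 % solid substrate at 25.0 s. In theta at 50.0 s, with each step taken net, target is made more slowly than it is used, at 0.250 of that rate. Counting the forward rate of step 2 alone, theta's target then passes into isomer of the product 86 times as fast as into side product, and theta holds 31.1 % isomer of the product against 7.92 % side product.

The constants used here were chosen freely; the flask was simulated.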